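**Strategy.** The middle flavan unit is not taken from epicatechin: its pyran ring C is grown onto a phloroglucinol-type ring A that already carries the top unit at the future C6. That ring is converted into a 3-alkoxyaryne (C4a≡C8a, flanked by the C5 benzyloxy group), which is annulated with a syn-β-hydroxy-α-alkoxy aldehyde: the alkoxide O1 adds to C8a and the resulting C4a anion closes on the aldehyde carbon C4. One operation thus makes the O1–C8a and C4a–C4 bonds, fixes the 4→6 linkage by symmetry of the aryl ring, and delivers a flavan-4-ol ready for 4β→8 coupling with the bottom unit; global galloylation and hydrogenolysis finish.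

Key step: step 11

Remark: flavan numbering (O1, C2, C3, C4, C4a, C5 to C8, C8a) is used for each unit; 21 is carried on as its two C4 epimers because C4 is ionised again in step 12; 3,4,5-tris(benzyloxy)benzoyl chloride is assumed to be a commercial acylating reagent.

**Route**

Step 1
Reactants: 1 (−)-epicatechin
Product: 2 5,7,3',4'-tetra-O-benzyl-(−)-epicatechin
Conditions: BnBr, K2CO3, DMF, 0 °C → rt
Reagents that add atoms: benzyl bromide, BrCc1ccccc1
Why: Williamson etherification in which K2CO3 deprotonates only the four phenols, so the aliphatic 3-OH stays free and no stereocentre is touched.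

Step 2
Reactants: 2 5,7,3',4'-tetra-O-benzyl-(−)-epicatechin
Product: 3 3-O-allyl-5,7,3',4'-tetra-O-benzyl-(−)-epicatechin
Conditions: NaH, allyl bromide, Bu4NI (cat.), THF/DMF, 0 °C → rt
Reagents that add atoms: allyl bromide, C=CCBr
Why: Williamson etherification of the secondary alkoxide gives an ether that cannot migrate, survives Lewis acid, organolithium and fluoride, and is removed later together with the second allyl group.

Step 3
Reactants: 3 3-O-allyl-5,7,3',4'-tetra-O-benzyl-(−)-epicatechin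
Product: 4 3-O-allyl-5,7,3',4'-tetra-O-benzyl-4β-(2-ethoxyethoxy)epicatechin
Conditions: DDQ, 2-ethoxyethanol, CH2Cl2, rt
Reagents that add atoms: 2-ethoxyethanol, CCOCCO
Why: DDQ benzylic oxidation (hydride abstraction at C4 of the electron-rich chroman) gives a C4 cation that the alcohol captures anti to the axial 3-O-allyl group, setting the 4β (3,4-trans) ether.

Step 4
Reactants: 4 3-O-allyl-5,7,3',4'-tetra-O-benzyl-4β-(2-ethoxyethoxy)epicatechin; 5 3,5-bis(benzyloxy)phenol (4 equiv)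
Product: 6 3-O-allyl-5,7,3',4'-tetra-O-benzyl-4β-[2,6-bis(benzyloxy)-4-hydroxyphenyl]epicatechin
Conditions: TMSOTf (0.2 equiv), CH2Cl2, 4 Å molecular sieves, −78 → −40 °C
Reagents that add atoms: none
Why: TMSOTf-promoted Friedel–Crafts alkylation in which the C4 ether ionises to the benzylic cation, which the phenol should attack mainly through the carbon para to its hydroxyl (giving the locally symmetric 2,6-bis(benzyloxy)-4-hydroxyphenyl ring) and anti to the axial 3-O-allyl group, setting the 4β centre; the ortho-linked isomer is removed by chromatography.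

Step 5
Reactants: 6 3-O-allyl-5,7,3',4'-tetra-O-benzyl-4β-[2,6-bis(benzyloxy)-4-hydroxyphenyl]epicatechin
Product: 7 3-O-allyl-5,7,3',4'-tetra-O-benzyl-4β-[2,6-bis(benzyloxy)-3-bromo-4-hydroxyphenyl]epicatechin
Conditions: NBS (1.0 equiv), i-Pr2NH (cat.), CH2Cl2, −78 °C
Reagents that add atoms: N-bromosuccinimide, O=C1CCC(=O)N1Br
Why: amine-catalysed ortho-bromination of a phenol, which is far faster on the free phenol ring than on the ether rings, and the two ortho carbons are equivalent so a single bromophenol should result.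

Step 6
Reactants: 7 3-O-allyl-5,7,3',4'-tetra-O-benzyl-4β-[2,6-bis(benzyloxy)-3-bromo-4-hydroxyphenyl]epicatechin
Product: 10 3-O-allyl-5,7,3',4'-tetra-O-benzyl-4β-[2,6-bis(benzyloxy)-4-(trifluoromethylsulfonyloxy)-3-(trimethylsilyl)phenyl]epicatechin, via trimethylsilyl ether 8 (not isolated), via lithium phenoxide 9 (not isolated)
Conditions: (Me3Si)2NH, THF, 65 °C, evaporate; n-BuLi, THF, −100 °C; Tf2O, −100 → −78 °C
Reagents that add atoms: hexamethyldisilazane, C[Si](C)(C)N[Si](C)(C)C; trifluoromethanesulfonic anhydride, O=S(=O)(OS(=O)(=O)C(F)(F)F)C(F)(F)F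
Why: O-silylation, bromine–lithium exchange and retro-Brook 1,3-shift of silicon from O to C give the ortho-silyl phenoxide, which Tf2O traps as the ortho-silylaryl triflate; the substrate holds only ethers, so no group competes for n-BuLi at −100 °C.

Step 7
Reactants: 11 (S)-4-benzyl-2-oxazolidinone; 12 2-(allyloxy)acetic acid
Product: 14 (S)-3-[2-(allyloxy)acetyl]-4-benzyl-2-oxazolidinone, via mixed pivalic anhydride 13 (not isolated)
Conditions: t-BuCOCl, Et3N, THF, −20 °C; then 11, LiCl, −20 °C → rt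
Reagents that add atoms: none
Why: N-acylation of the oxazolidinone by a mixed anhydride (LiCl-assisted), the standard entry to glycolate imides for the Evans aldol reaction.

Step 8
Reactants: 14 (S)-3-[2-(allyloxy)acetyl]-4-benzyl-2-oxazolidinone; 15 3,4-bis(benzyloxy)benzaldehyde
Product: 17 (S)-3-[(2S,3R)-2-(allyloxy)-3-[3,4-bis(benzyloxy)phenyl]-3-hydroxypropanoyl]-4-benzyl-2-oxazolidinone, via boron enolate 16 (not isolated)
Conditions: n-Bu2BOTf, Et3N, CH2Cl2, −78 → 0 °C; then 15, −78 → 0 °C; MeOH/H2O2 work-up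
Reagents that add atoms: none
Why: Evans syn-aldol reaction in which the (Z)-boron enolate reacts through a Zimmerman–Traxler chair on the face opposite the benzyl group of the auxiliary, setting (2S,3R), the syn relationship that becomes 2,3-cis in the flavan.

Step 9
Reactants: 17 (S)-3-[(2S,3R)-2-(allyloxy)-3-[3,4-bis(benzyloxy)phenyl]-3-hydroxypropanoyl]-4-benzyl-2-oxazolidinone
Product: 18 (2S,3R)-2-(allyloxy)-3-[3,4-bis(benzyloxy)phenyl]-3-hydroxy-N-methoxy-N-methylpropanamide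
Conditions: MeNHOMe·HCl, AlMe3, CH2Cl2, −20 → 0 °C
Reagents that add atoms: N,O-dimethylhydroxylamine hydrochloride, CNOC.Cl
Why: Weinreb transamidation by the aluminium amide, assisted by the free β-hydroxyl, releases the auxiliary without touching either stereocentre.

Step 10
Reactants: 18 (2S,3R)-2-(allyloxy)-3-[3,4-bis(benzyloxy)phenyl]-3-hydroxy-N-methoxy-N-methylpropanamide
Product: 19 (2S,3R)-2-(allyloxy)-3-[3,4-bis(benzyloxy)phenyl]-3-hydroxypropanal
Conditions: i-Bu2AlH (2.5 equiv), THF, −78 °C; aq. potassium sodium tartrate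
Reagents that add atoms: none
Why: i-Bu2AlH reduction of a Weinreb amide stops at the chelated hemiaminal and gives the aldehyde on work-up; the crude β-hydroxy aldehyde is used at once to limit epimerisation and retro-aldol cleavage.

Step 11
Reactants: 10 3-O-allyl-5,7,3',4'-tetra-O-benzyl-4β-[2,6-bis(benzyloxy)-4-(trifluoromethylsulfonyloxy)-3-(trimethylsilyl)phenyl]epicatechin; 19 (2S,3R)-2-(allyloxy)-3-[3,4-bis(benzyloxy)phenyl]-3-hydroxypropanal (2.5 equiv)
Product: 21 3-O-allyl-5,7,3',4'-tetra-O-benzylepicatechin-(4β→6)-[3-O-allyl-5,7,3',4'-tetra-O-benzyl-4-hydroxyepicatechin] (both C4 epimers), via aryne 20 (not isolated)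
Conditions: CsF (4 equiv), MeCN–toluene, 4 Å molecular sieves, rt, slow addition of 10
Reagents that add atoms: none
Why: Proposed new method: fluoride-induced 1,2-elimination of 10 gives aryne 20, the alkoxide of 19 adds to C8a (the aryne carbon remote from the C5 benzyloxy group, as with all 3-alkoxyarynes), and the C4a aryl anion so formed, stabilised by the adjacent oxygen, adds to the pendant aldehyde carbon C4. The closest known reaction type is the aryne annulation of salicylaldehydes to xanthen-9-ols and of salicylates to xanthones (phenoxide addition, then carbonyl capture by the aryl anion); an aliphatic β-hydroxy aldehyde has not been used in this way. The pyran ring (O1–C2–C3–C4–C4a–C8a) closes by 6-exo-trig attack of C4a on the C=O group. C2 and C3 come unchanged from the aldol adduct because no bond to either is broken, and the new carbinol centre C4 needs no control because it is ionised in step 12. The step needs O-addition at C8a rather than C4a, which the C5 benzyloxy group secures, and ring closure faster than protonation of the aryl anion, which the six-membered transition state and the reactive aldehyde should favour.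

Step 12
Reactants: 21 3-O-allyl-5,7,3',4'-tetra-O-benzylepicatechin-(4β→6)-[3-O-allyl-5,7,3',4'-tetra-O-benzyl-4-hydroxyepicatechin]; 2 5,7,3',4'-tetra-O-benzyl-(−)-epicatechin (4 equiv)
Product: 22 dodeca-O-benzyl trimer epicatechin-(4β→6)-epicatechin-(4β→8)-epicatechin with 3-O-allyl groups on the top and middle units and a free 3-OH on the bottom unit
Conditions: TMSOTf (0.3 equiv), CH2Cl2, 4 Å molecular sieves, −78 → −40 °C; Et3N quench
Reagents that add atoms: none
Why: Lewis-acid Friedel–Crafts coupling of a flavan-4-ol in which ionisation at C4 (loss of the hydroxyl as water) gives the benzylic cation, which C8 of 2 (its most nucleophilic carbon, used in excess to suppress self-condensation) attacks anti to the axial 3-O-allyl group, setting the 4β (3,4-trans) centre.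

Step 13
Reactants: 22 dodeca-O-benzyl trimer with two 3-O-allyl groups
Product: 24 dodeca-O-benzyl trimer with three free 3-hydroxyls, via bis(prop-1-enyl) ether 23 (not isolated)
Conditions: [Ir(cod)(PMePh2)2]PF6 (5 mol %, H2-activated), THF, rt; then 1 M HCl, acetone–THF, rt
Reagents that add atoms: none
Why: iridium-catalysed isomerisation of allyl to prop-1-enyl ethers followed by mild acid hydrolysis of the enol ethers frees both C3 hydroxyls without affecting benzyl ethers or interflavan bonds.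

Step 14
Reactants: 24 dodeca-O-benzyl trimer with three free 3-hydroxyls
Product: 25 dodeca-O-benzyl trimer tris[3,4,5-tris(benzyloxy)benzoate]
Conditions: 3,4,5-tris(benzyloxy)benzoyl chloride (6 equiv), Et3N, DMAP, CH2Cl2, 0 → 40 °C
Reagents that add atoms: 3,4,5-tris(benzyloxy)benzoyl chloride (three molecules are incorporated, one per hydroxyl), O=C(Cl)c1cc(OCc2ccccc2)c(OCc2ccccc2)c(OCc2ccccc2)c1.O=C(Cl)c1cc(OCc2ccccc2)c(OCc2ccccc2)c(OCc2ccccc2)c1.O=C(Cl)c1cc(OCc2ccccc2)c(OCc2ccccc2)c(OCc2ccccc2)c1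
Why: DMAP-catalysed acylation by the acid chloride esterifies each of the three secondary C3 hydroxyls, one acyl group per hydroxyl, with retention since only O–H bonds react.

Step 15
Reactants: 25 dodeca-O-benzyl trimer tris[3,4,5-tris(benzyloxy)benzoate]
Product: 26 epicatechin-3-O-gallate-(4β→6)-epicatechin-3-O-gallate-(4β→8)-epicatechin-3-O-gallate (CNP0183218.1)
Conditions: H2 (1 atm), Pd(OH)2/C, THF–MeOH–H2O, rt
Reagents that add atoms: none
Why: hydrogenolysis of the 21 benzyl ethers over Pd(OH)2/C leaves the gallate esters, the interflavan C–C bonds and all stereocentres intact.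

**Compound list**

1 | (−)-epicatechin | O[C@@H]1Cc2c(O)cc(O)cc2O[C@@H]1c1ccc(O)c(O)c1 | starting material
2 | 5,7,3',4'-tetra-O-benzyl-(−)-epicatechin | O[C@@H]1Cc2c(OCc3ccccc3)cc(OCc3ccccc3)cc2O[C@@H]1c1ccc(OCc2ccccc2)c(OCc2ccccc2)c1 | intermediate
3 | 3-O-allyl-5,7,3',4'-tetra-O-benzyl-(−)-epicatechin | C=CCO[C@@H]1Cc2c(OCc3ccccc3)cc(OCc3ccccc3)cc2O[C@@H]1c1ccc(OCc2ccccc2)c(OCc2ccccc2)c1 | intermediate
4 | 3-O-allyl-5,7,3',4'-tetra-O-benzyl-4β-(2-ethoxyethoxy)epicatechin (2,3-cis-3,4-trans) | C=CCO[C@@H]1[C@@H](OCCOCC)c2c(OCc3ccccc3)cc(OCc3ccccc3)cc2O[C@@H]1c1ccc(OCc2ccccc2)c(OCc2ccccc2)c1 | intermediate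
5 | 3,5-bis(benzyloxy)phenol | Oc1cc(OCc2ccccc2)cc(OCc2ccccc2)c1 | starting material
6 | 3-O-allyl-5,7,3',4'-tetra-O-benzyl-4β-[2,6-bis(benzyloxy)-4-hydroxyphenyl]epicatechin | C=CCO[C@@H]1[C@@H](c2c(OCc3ccccc3)cc(O)cc2OCc2ccccc2)c2c(OCc3ccccc3)cc(OCc3ccccc3)cc2O[C@@H]1c1ccc(OCc2ccccc2)c(OCc2ccccc2)c1 | intermediate
7 | 3-O-allyl-5,7,3',4'-tetra-O-benzyl-4β-[2,6-bis(benzyloxy)-3-bromo-4-hydroxyphenyl]epicatechin | C=CCO[C@@H]1[C@@H](c2c(OCc3ccccc3)cc(O)c(Br)c2OCc2ccccc2)c2c(OCc3ccccc3)cc(OCc3ccccc3)cc2O[C@@H]1c1ccc(OCc2ccccc2)c(OCc2ccccc2)c1 | intermediate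
8 | O-trimethylsilyl ether of 7 | C=CCO[C@@H]1[C@@H](c2c(OCc3ccccc3)cc(O[Si](C)(C)C)c(Br)c2OCc2ccccc2)c2c(OCc3ccccc3)cc(OCc3ccccc3)cc2O[C@@H]1c1ccc(OCc2ccccc2)c(OCc2ccccc2)c1 | intermediate
9 | lithium phenoxide with the trimethylsilyl group on the former bromine-bearing carbon | C=CCO[C@@H]1[C@@H](c2c(OCc3ccccc3)cc([O-])c([Si](C)(C)C)c2OCc2ccccc2)c2c(OCc3ccccc3)cc(OCc3ccccc3)cc2O[C@@H]1c1ccc(OCc2ccccc2)c(OCc2ccccc2)c1.[Li+] | intermediate
10 | 3-O-allyl-5,7,3',4'-tetra-O-benzyl-4β-[2,6-bis(benzyloxy)-4-(trifluoromethylsulfonyloxy)-3-(trimethylsilyl)phenyl]epicatechin | C=CCO[C@@H]1[C@@H](c2c(OCc3ccccc3)cc(OS(=O)(=O)C(F)(F)F)c([Si](C)(C)C)c2OCc2ccccc2)c2c(OCc3ccccc3)cc(OCc3ccccc3)cc2O[C@@H]1c1ccc(OCc2ccccc2)c(OCc2ccccc2)c1 | intermediate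
11 | (S)-4-benzyl-2-oxazolidinone | O=C1N[C@@H](Cc2ccccc2)CO1 | starting material
12 | 2-(allyloxy)acetic acid | C=CCOCC(=O)O | starting material
13 | 2-(allyloxy)acetic pivalic anhydride | C=CCOCC(=O)OC(=O)C(C)(C)C | intermediate
14 | (S)-3-[2-(allyloxy)acetyl]-4-benzyl-2-oxazolidinone | C=CCOCC(=O)N1[C@@H](Cc2ccccc2)COC1=O | intermediate
15 | 3,4-bis(benzyloxy)benzaldehyde | O=Cc1ccc(OCc2ccccc2)c(OCc2ccccc2)c1 | starting material
16 | (Z)-dibutylboron enolate of 14 | C=CCO/C=C(\OB(CCCC)CCCC)N1[C@@H](Cc2ccccc2)COC1=O | intermediate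
17 | (S)-3-[(2S,3R)-2-(allyloxy)-3-[3,4-bis(benzyloxy)phenyl]-3-hydroxypropanoyl]-4-benzyl-2-oxazolidinone | O=C(N1[C@@H](Cc2ccccc2)COC1=O)[C@@H](OCC=C)[C@@H](c1ccc(OCc2ccccc2)c(OCc2ccccc2)c1)O | intermediate
18 | (2S,3R)-2-(allyloxy)-3-[3,4-bis(benzyloxy)phenyl]-3-hydroxy-N-methoxy-N-methylpropanamide | CON(C)C(=O)[C@@H](OCC=C)[C@@H](c1ccc(OCc2ccccc2)c(OCc2ccccc2)c1)O | intermediate
19 | (2S,3R)-2-(allyloxy)-3-[3,4-bis(benzyloxy)phenyl]-3-hydroxypropanal | O=C[C@@H](OCC=C)[C@@H](c1ccc(OCc2ccccc2)c(OCc2ccccc2)c1)O | intermediate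
20 | aryne from 10 (triple bond between the former silyl- and triflyloxy-bearing carbons) | C=CCO[C@@H]1[C@@H](C2=C(OCc3ccccc3)C#CC=C2OCc2ccccc2)c2c(OCc3ccccc3)cc(OCc3ccccc3)cc2O[C@@H]1c1ccc(OCc2ccccc2)c(OCc2ccccc2)c1 | intermediate
21 | 3-O-allyl-tetra-O-benzylepicatechin-(4β→6)-[3-O-allyl-5,7,3',4'-tetra-O-benzyl-4-hydroxyepicatechin], C4 epimers | C=CCO[C@@H]1[C@@H](c2c(OCc3ccccc3)cc3c(c2OCc2ccccc2)C(O)[C@@H](OCC=C)[C@@H](c2ccc(OCc4ccccc4)c(OCc4ccccc4)c2)O3)c2c(OCc3ccccc3)cc(OCc3ccccc3)cc2O[C@@H]1c1ccc(OCc2ccccc2)c(OCc2ccccc2)c1 | intermediate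
22 | dodeca-O-benzyl trimer, 3-O-allyl on top and middle units, free 3-OH on bottom unit | C=CCO[C@@H]1[C@@H](c2c(OCc3ccccc3)cc3c(c2OCc2ccccc2)[C@H](c2c(OCc4ccccc4)cc(OCc4ccccc4)c4c2O[C@H](c2ccc(OCc5ccccc5)c(OCc5ccccc5)c2)[C@H](O)C4)[C@@H](OCC=C)[C@@H](c2ccc(OCc4ccccc4)c(OCc4ccccc4)c2)O3)c2c(OCc3ccccc3)cc(OCc3ccccc3)cc2O[C@@H]1c1ccc(OCc2ccccc2)c(OCc2ccccc2)c1 | intermediate
23 | bis(prop-1-enyl) ether of the trimer (E/Z not defined) | CC=CO[C@@H]1[C@@H](c2c(OCc3ccccc3)cc3c(c2OCc2ccccc2)[C@H](c2c(OCc4ccccc4)cc(OCc4ccccc4)c4c2O[C@H](c2ccc(OCc5ccccc5)c(OCc5ccccc5)c2)[C@H](O)C4)[C@@H](OC=CC)[C@@H](c2ccc(OCc4ccccc4)c(OCc4ccccc4)c2)O3)c2c(OCc3ccccc3)cc(OCc3ccccc3)cc2O[C@@H]1c1ccc(OCc2ccccc2)c(OCc2ccccc2)c1 | intermediate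
24 | dodeca-O-benzyl trimer with three free 3-hydroxyls | O[C@@H]1[C@@H](c2c(OCc3ccccc3)cc3c(c2OCc2ccccc2)[C@H](c2c(OCc4ccccc4)cc(OCc4ccccc4)c4c2O[C@H](c2ccc(OCc5ccccc5)c(OCc5ccccc5)c2)[C@H](O)C4)[C@@H](O)[C@@H](c2ccc(OCc4ccccc4)c(OCc4ccccc4)c2)O3)c2c(OCc3ccccc3)cc(OCc3ccccc3)cc2O[C@@H]1c1ccc(OCc2ccccc2)c(OCc2ccccc2)c1 | intermediate
25 | dodeca-O-benzyl trimer tris[3,4,5-tris(benzyloxy)benzoate] | O=C(O[C@@H]1[C@@H](c2c(OCc3ccccc3)cc3c(c2OCc2ccccc2)[C@H](c2c(OCc4ccccc4)cc(OCc4ccccc4)c4c2O[C@H](c2ccc(OCc5ccccc5)c(OCc5ccccc5)c2)[C@H](OC(=O)c2cc(OCc5ccccc5)c(OCc5ccccc5)c(OCc5ccccc5)c2)C4)[C@@H](OC(=O)c2cc(OCc4ccccc4)c(OCc4ccccc4)c(OCc4ccccc4)c2)[C@@H](c2ccc(OCc4ccccc4)c(OCc4ccccc4)c2)O3)c2c(OCc3ccccc3)cc(OCc3ccccc3)cc2O[C@@H]1c1ccc(OCc2ccccc2)c(OCc2ccccc2)c1)c1cc(OCc2ccccc2)c(OCc2ccccc2)c(OCc2ccccc2)c1 | intermediate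
26 | epicatechin-3-O-gallate-(4β→6)-epicatechin-3-O-gallate-(4β→8)-epicatechin-3-O-gallate | O=C(O[C@@H]1[C@@H](c2c(O)cc3c(c2O)[C@H](c2c(O)cc(O)c4c2O[C@H](c2ccc(O)c(O)c2)[C@H](OC(=O)c2cc(O)c(O)c(O)c2)C4)[C@@H](OC(=O)c2cc(O)c(O)c(O)c2)[C@@H](c2ccc(O)c(O)c2)O3)c2c(O)cc(O)cc2O[C@@H]1c1ccc(O)c(O)c1)c1cc(O)c(O)c(O)c1 | target

**Step count.** Total: 15 steps. Longest linear sequence: 11 steps (steps 1–6 and 11–15); steps 7–10 form the convergent branch.

**Steps most likely to fail**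

1. Step 11 (proposed new method). The aryl anion may be protonated before it reaches the aldehyde, giving only O-arylation, or the β-hydroxy aldehyde may undergo retro-aldol cleavage or α-epimerisation under fluoride. The fallback makes the two bonds one after the other by known reactions and sets out from 10 and 18. CsF in MeCN–toluene would effect the known O–H insertion of an aryne into an aliphatic alcohol, with the same regiochemistry, to give the aryl ether Weinreb amide F1. i-Bu2AlH at −78 °C would reduce it to the aryloxy aldehyde F2. Treatment of F2 with TMSOTf in CH2Cl2 at −78 °C in the presence of 2 would close ring C by intramolecular Friedel–Crafts hydroxyalkylation at either of the two equivalent carbons ortho to O1, ionise the resulting flavan-4-ol and couple it with C8 of 2. The fallback comes back to the route at 22.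

2. Step 4. Regioselectivity may be poor, with alkylation ortho rather than para to the phenolic hydroxyl. The fallback sets out from 4 and uses phloroglucinol (benzene-1,3,5-triol, in excess, TMSOTf, THF–CH2Cl2), whose threefold symmetry allows only one C-aryl adduct, the triol F3. The unhindered para hydroxyl would be silylated selectively (t-BuPh2SiCl, imidazole, DMF, −20 °C) to the silyl ether F4. The two hydroxyls flanking the flavanyl group would then be benzylated (BnBr, K2CO3) to the dibenzyl ether F5, and Bu4NF would remove the silyl group. The fallback comes back to the route at 6.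

3. Step 6. Bromine–lithium exchange on a polyether may be incomplete, or the aryllithium may be quenched before the silyl shift. The fallback sets out from 6, omits the bromination and uses directed ortho-metalation. Isopropyl isocyanate (Et3N cat.) would give the carbamate F6. In-situ N-silylation (t-BuMe2SiOTf, TMEDA), lithiation with n-BuLi at −78 °C at either of the two equivalent ortho carbons and Me3SiCl would give the ortho-silyl carbamate F7. Et2NH/DBU in MeCN at 40 °C followed by PhNTf2 would cleave the carbamate and triflate the phenoxide. The fallback comes back to the route at 10.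

**Further compounds**

F1 | step 11 | aryl ether Weinreb amide: 4-O-[(1R,2S)-2-(allyloxy)-1-[3,4-bis(benzyloxy)phenyl]-3-(N-methoxy-N-methylamino)-3-oxopropyl] ether of 6 | C=CCO[C@@H]1[C@@H](c2c(OCc3ccccc3)cc(O[C@H](c3ccc(OCc4ccccc4)c(OCc4ccccc4)c3)[C@H](OCC=C)C(=O)N(C)OC)cc2OCc2ccccc2)c2c(OCc3ccccc3)cc(OCc3ccccc3)cc2O[C@@H]1c1ccc(OCc2ccccc2)c(OCc2ccccc2)c1
F2 | step 11 | aryloxy aldehyde from reduction of F1 | C=CCO[C@@H]1[C@@H](c2c(OCc3ccccc3)cc(O[C@H](c3ccc(OCc4ccccc4)c(OCc4ccccc4)c3)[C@H](OCC=C)C=O)cc2OCc2ccccc2)c2c(OCc3ccccc3)cc(OCc3ccccc3)cc2O[C@@H]1c1ccc(OCc2ccccc2)c(OCc2ccccc2)c1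
F3 | step 4 | 3-O-allyl-5,7,3',4'-tetra-O-benzyl-4β-(2,4,6-trihydroxyphenyl)epicatechin | C=CCO[C@@H]1[C@@H](c2c(O)cc(O)cc2O)c2c(OCc3ccccc3)cc(OCc3ccccc3)cc2O[C@@H]1c1ccc(OCc2ccccc2)c(OCc2ccccc2)c1
F4 | step 4 | 4β-[4-(tert-butyldiphenylsilyloxy)-2,6-dihydroxyphenyl] analogue of F3 | C=CCO[C@@H]1[C@@H](c2c(O)cc(O[Si](c3ccccc3)(c3ccccc3)C(C)(C)C)cc2O)c2c(OCc3ccccc3)cc(OCc3ccccc3)cc2O[C@@H]1c1ccc(OCc2ccccc2)c(OCc2ccccc2)c1
F5 | step 4 | 4β-[2,6-bis(benzyloxy)-4-(tert-butyldiphenylsilyloxy)phenyl] analogue of F3 | C=CCO[C@@H]1[C@@H](c2c(OCc3ccccc3)cc(O[Si](c3ccccc3)(c3ccccc3)C(C)(C)C)cc2OCc2ccccc2)c2c(OCc3ccccc3)cc(OCc3ccccc3)cc2O[C@@H]1c1ccc(OCc2ccccc2)c(OCc2ccccc2)c1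
F6 | step 6 | N-isopropylcarbamate of phenol 6 | C=CCO[C@@H]1[C@@H](c2c(OCc3ccccc3)cc(OC(=O)NC(C)C)cc2OCc2ccccc2)c2c(OCc3ccccc3)cc(OCc3ccccc3)cc2O[C@@H]1c1ccc(OCc2ccccc2)c(OCc2ccccc2)c1
F7 | step 6 | ortho-trimethylsilyl N-isopropylcarbamate | C=CCO[C@@H]1[C@@H](c2c(OCc3ccccc3)cc(OC(=O)NC(C)C)c([Si](C)(C)C)c2OCc2ccccc2)c2c(OCc3ccccc3)cc(OCc3ccccc3)cc2O[C@@H]1c1ccc(OCc2ccccc2)c(OCc2ccccc2)c1
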